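## The problem

CNP0270314.1 consists of a 2-methyl-1,4-benzoquinone (ring A) and a δ-lactone (ring B: O1, C2(=O), C3, C4, C5, C6) that are not fused but joined through a ten-carbon chain, numbered C1' to C10' from the quinone; C7 denotes the carbinol carbon of the 2-hydroxypropan-2-yl group on C6. The chain is a geranyl unit (E olefins C2'=C3' and C6'=C7') lengthened by C8' to C10', so its two E olefins are best bought with the terpene and not made. The third olefin, C10'=C3, is exocyclic to ring B and holds C9' on the side of the C2 carbonyl (Z); this is the less stable arrangement, so aldol condensation, olefination of a lactone or any equilibration would favour the wrong isomer. C6 (R) is the only stereocentre; nothing else in the molecule can direct it, so it must come from a catalyst or a purchased building block, and once set it sits next to a tertiary alcohol that ionises easily. The quinone does not tolerate organometallic reagents, hydrides or bases and has to travel as a protected hydroquinone; the 1,5-diene chain cyclises or isomerises in strong acid; the alkylidene lactone is a Michael acceptor that can lose its geometry by reversible addition. The feature that opens the route is the substitution of C3: it carries the C2 carbonyl and the C4 methylene and is double-bonded to C10', whose single hydrogen lies cis to C4. That is exactly what a cis addition of H and C4 to a C10'≡C3 ynoate leaves behind, and C6, two atoms beyond C4, is oxygenated as it would be if C4–C5–C6 came from an allylic alcohol.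

## Retrosynthesis

**24 ⇒ 23.** The two quinone carbonyls of target 24 are traced back to the methyl ethers of hydroquinone dimethyl ether 23. Against acetals or benzyl ethers, methyl ethers survive every organometallic, ruthenium and borane step that precedes and fall in one oxidative operation. The forward reaction must oxidise only the arene and leave three olefins, the lactone and the tertiary alcohol.

**23 ⇒ 22 ⇒ 21.** The O1–C2 bond of ring B is cut, giving the open dihydroxy methyl ester 22 and its tertiary trimethylsilyl ether 21. Cutting C3=C10' instead would call for an olefination with no control of geometry, whereas the open ester already contains the Z olefin. The forward ring closure has to choose the secondary C6 hydroxyl (six-membered ring) over the tertiary one and must not isomerise the enoate.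

**21 ⇒ 20 ⇒ 19.** The C6–H bond is cut, so that the only stereocentre comes from ketone 20 by a catalyst-controlled reduction; 20 is the silyl ether of hydroxy ketone 19. Carrying a preformed C6 carbinol through the next disconnection is not possible, because that step turns C6 into a carbonyl. The silyl group makes C7 an unambiguous large substituent and removes an acidic hydroxyl from the reduction.

**19 ⇒ 14 + 17.** The C3–C4 bond and the C10'–H bond are cut together. This returns ynoate 14, whose triple bond is C10'≡C3, and racemic 2-methylpent-4-ene-2,3-diol 17, whose vinyl group supplies C4 and C5 and whose allylic carbinol becomes the C6 ketone through dienol 18. Compared with cutting C10'=C3 or C4–C5, this is the only cut that makes the difficult olefin geometry a consequence of mechanism, and it needs no protecting group on either partner. The precursor is simpler by the whole C4 to C7 unit and by the olefin. The forward ruthenium-catalysed alkene–alkyne coupling must bond C4 to the ester-bearing carbon, add H and C4 cis, and ignore the two trisubstituted chain olefins.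

**14 ⇒ 13 ⇒ 12 ⇒ 11.** The bond between the ester carbon (C2) and C3 is cut: ynoate 14 comes from acetylide 13 of terminal alkyne 12, which is the desilylated form of silylalkyne 11. Carboxylation at the end keeps the electrophilic ynoate out of the organolithium steps.

**11 ⇒ 8 + 10 (from 9).** The C8'–C9' bond is cut between allylic bromide 8 and lithiated 1-(trimethylsilyl)propyne 10, made from 9. This adds exactly the three carbons C9', C10' and C3 to a geranyl terminus, and the silyl group suppresses the allenic mode of the anion. The forward displacement must occur at C8' without allylic transposition.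

**8 ⇒ 7 ⇒ 6.** The C8'–Br bond goes back to allylic alcohol 7 and this, by removal of the C8' oxygen, to the unfunctionalised geranyl arene 6. The forward allylic oxidation has to pick the E methyl group of the terminal olefin.

**6 ⇒ 5 + 4; 5 ⇒ 3 ⇒ 2 ⇒ 1.** The aryl–C1' bond is cut between aryl Grignard reagent 5 and geranyl bromide 4, which brings both E olefins of the chain in one purchased piece. Grignard reagent 5 comes from aryl bromide 3, made from 4-methoxy-2-methylphenol 1 by ortho bromination (2) and O-methylation; the substitution pattern of ring A is thus fixed by the directing power of a phenol.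

**17 ⇒ 16 ⇒ 15.** Both C7–CH3 bonds are cut: diol 17 arises from racemic methyl 2-hydroxybut-3-enoate 15 by double methyl addition through ketone 16.

## Roads not taken

**Alternative 1:** The benzene ring itself is cut. The chromium carbene complex A1, pentacarbonyl[(2E)-1-methoxybut-2-en-1-ylidene]chromium, would combine with the terminal skipped enyne lactone A2 and one of its own carbonyl ligands in a Dötz benzannulation, closing ring A as the 4-methoxyphenol A3, which a mild oxidation would convert into 24.
- Merits: the three ring substituents are placed by the inherent regiochemistry of the benzannulation (larger alkyne substituent next to the new phenol), no aryl–allyl coupling is needed, and A3 is oxidised to the quinone at least as easily as a dimethyl ether; in this last respect the road is as good as or better than the chosen one.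
- Weak points: a stoichiometric chromium complex is used on the most advanced intermediate; A2 has a CH2 group that is both propargylic and allylic and isomerises readily; and A2 must already contain the Z-alkylidene lactone and the C6 stereocentre, so the benzannulation contributes nothing to the two real difficulties.
- Comparison: the chosen plan sets against the mild final oxidation a key step that creates the Z olefin itself, and a chain whose E olefins are bought, whereas A2 would have to be assembled olefin by olefin.

**Alternative 2:** The C1'–C2' bond and the C3'–CH3 bond are cut. Cp2ZrCl2-catalysed methylalumination (AlMe3) of the terminal alkyne of chain fragment A4, followed in the same flask by Pd(PPh3)4-catalysed coupling with benzyl chloride A5, would give arylated triene A6.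
- Merits: the carbometalation sets the C2'=C3' olefin with reliably high E selectivity, the benzyl coupling has no allylic-transposition ambiguity (in that respect it is better than the copper-catalysed allylation of step 3), and the stereocentre could be taken from a dihydroxylation or the chiral pool early on.
- Weak points: A4 must contain the C6'=C7' olefin and the Z-configured trisubstituted allylic silyl ether, both made by separate stereoselective steps; and A6 carries C2 at the alcohol oxidation level, so desilylation, oxidation and ring closure are still needed to reach 23.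
- Comparison: the chosen plan sets against the cleaner aryl–chain junction the purchase of both E olefins in geranyl bromide 4, the correct oxidation level of C2 throughout, and a clearly shorter sequence.

**Alternative 3:** The C5'–C6' bond is cut. Cathodic nickel catalysis (NiBr2(dme) with 2,2'-bipyridine) would couple the N-hydroxyphthalimide ester A7 of the aryl hexenoic acid, after decarboxylation, with the E vinyl iodide lactone A8 to give A9, which is identical with 23.
- Merits: this is the most convergent road, since two halves of similar size are joined late, the vinyl iodide geometry is transferred with retention, and free hydroxyl and lactone groups are tolerated; in convergence it is better than the chosen plan, which is linear over thirteen steps.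
- Weak points: A8 needs a stereodefined vinyl iodide and, again, the Z-alkylidene lactone with its stereocentre, i.e. the hard element must be solved separately; the alkylidene lactone of A8 and A9 is an acceptor for the primary alkyl radical and is reducible at the cathode; dedicated electrochemical equipment is required.
- Comparison: the chosen plan sets against the higher convergence a short linear sequence that starts from an intact geranyl skeleton and a key step that makes the Z olefin and the C3–C4 bond at once without protecting groups; the endgame from 23 would be the same on both roads.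

Key step: step 10

Remark: the alkene partner CH2=CH–CH(OH)–C(CH3)2OH has six carbons and is named 2-methylpent-4-ene-2,3-diol; it is used as the racemate. Geranyl bromide is taken as the commercial C10 unit.

## Route

Step 1
Reactants: 1 4-methoxy-2-methylphenol
Product: 2 2-bromo-4-methoxy-6-methylphenol
Conditions: NBS (1.0 equiv), CH2Cl2, 0 °C
Reagents that add atoms: N-bromosuccinimide, O=C1CCC(=O)N1Br
Why: Electrophilic aromatic bromination; the free hydroxyl is the strongest director, its para position carries the methoxy group and one ortho position the methyl group, so bromine should enter the remaining ortho position.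

Step 2
Reactants: 2 2-bromo-4-methoxy-6-methylphenol
Product: 3 1-bromo-2,5-dimethoxy-3-methylbenzene
Conditions: MeI, K2CO3, acetone, reflux
Reagents that add atoms: iodomethane, CI
Why: Williamson ether synthesis on the phenoxide; the aryl bromide is inert under these conditions.

Step 3
Reactants: 3 1-bromo-2,5-dimethoxy-3-methylbenzene; 4 geranyl bromide [(2E)-1-bromo-3,7-dimethylocta-2,6-diene]
Product: 6 1-[(2E)-3,7-dimethylocta-2,6-dien-1-yl]-2,5-dimethoxy-3-methylbenzene, via arylmagnesium bromide 5 (not isolated)
Conditions: Mg, THF, 40 °C; then CuI (10 mol %), 4, THF, −20 °C to rt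
Reagents that add atoms: none
Why: Grignard formation followed by copper-catalysed allylic substitution; attack at the primary carbon of 4 keeps the E olefin, whereas attack at the γ-carbon would have to create a quaternary centre and is disfavoured.

Step 4
Reactants: 6 1-[(2E)-3,7-dimethylocta-2,6-dien-1-yl]-2,5-dimethoxy-3-methylbenzene
Product: 7 (2E,6E)-8-(2,5-dimethoxy-3-methylphenyl)-2,6-dimethylocta-2,6-dien-1-ol
Conditions: SeO2 (0.3 equiv), t-BuOOH (3 equiv), salicylic acid (0.1 equiv), CH2Cl2, 0 °C to rt
Reagents that add atoms: tert-butyl hydroperoxide, CC(C)(C)OO (oxygen passed on through selenium dioxide, O=[Se]=O)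
Why: Selenium dioxide allylic oxidation (ene reaction, then [2,3]-sigmatropic shift) with tert-butyl hydroperoxide as terminal oxidant; the reaction prefers the more substituted end of the most accessible trisubstituted olefin and the methyl group trans to the chain, which should give the E allylic alcohol at the chain terminus.

Step 5
Reactants: 7 (2E,6E)-8-(2,5-dimethoxy-3-methylphenyl)-2,6-dimethylocta-2,6-dien-1-ol
Product: 8 1-[(2E,6E)-8-bromo-3,7-dimethylocta-2,6-dien-1-yl]-2,5-dimethoxy-3-methylbenzene
Conditions: CBr4, PPh3, CH2Cl2, 0 °C
Reagents that add atoms: tetrabromomethane, BrC(Br)(Br)Br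
Why: Appel reaction; the primary allylic alcohol is displaced by bromide at the same carbon under neutral conditions, so neither the position nor the geometry of the olefin should change.

Step 6
Reactants: 8 1-[(2E,6E)-8-bromo-3,7-dimethylocta-2,6-dien-1-yl]-2,5-dimethoxy-3-methylbenzene; 9 1-(trimethylsilyl)propyne
Product: 11 [(5E,9E)-11-(2,5-dimethoxy-3-methylphenyl)-5,9-dimethylundeca-5,9-dien-1-yn-1-yl]trimethylsilane, via lithiated 1-(trimethylsilyl)propyne 10 (not isolated)
Conditions: 9, n-BuLi, THF, −78 to −20 °C; then 8, −78 to 0 °C
Reagents that add atoms: none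
Why: Alkylation of lithiated 1-(trimethylsilyl)propyne with a primary allylic bromide; the silyl group steers the ambident anion to react at its propargylic carbon, and direct displacement at C8' leaves the E olefin untouched.

Step 7
Reactants: 11 [(5E,9E)-11-(2,5-dimethoxy-3-methylphenyl)-5,9-dimethylundeca-5,9-dien-1-yn-1-yl]trimethylsilane
Product: 12 1-[(2E,6E)-3,7-dimethylundeca-2,6-dien-10-yn-1-yl]-2,5-dimethoxy-3-methylbenzene
Conditions: K2CO3 (0.3 equiv), MeOH, rt
Reagents that add atoms: none
Why: Base-catalysed protodesilylation of an alkynylsilane in methanol; nothing else in 11 reacts with methoxide at room temperature.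

Step 8
Reactants: 12 1-[(2E,6E)-3,7-dimethylundeca-2,6-dien-10-yn-1-yl]-2,5-dimethoxy-3-methylbenzene
Product: 14 methyl (6E,10E)-12-(2,5-dimethoxy-3-methylphenyl)-6,10-dimethyldodeca-6,10-dien-2-ynoate, via lithium acetylide 13 (not isolated)
Conditions: n-BuLi, THF, −78 °C; then ClCO2Me, −78 to 0 °C
Reagents that add atoms: methyl chloroformate, COC(=O)Cl
Why: Deprotonation of the terminal alkyne and acylation of the lithium acetylide; the acetylenic C–H is by far the most acidic site of 12.

Step 9
Reactants: 15 methyl 2-hydroxybut-3-enoate (racemic)
Product: 17 2-methylpent-4-ene-2,3-diol (racemic), via 3-hydroxypent-4-en-2-one 16 (not isolated)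
Conditions: MeMgBr (3.5 equiv), THF, 0 °C to rt
Reagents that add atoms: methylmagnesium bromide, C[Mg]Br
Why: Double Grignard addition to an ester after deprotonation of the hydroxyl; the racemate suffices because the carbinol centre is destroyed in step 10.

Step 10
Reactants: 14 methyl (6E,10E)-12-(2,5-dimethoxy-3-methylphenyl)-6,10-dimethyldodeca-6,10-dien-2-ynoate; 17 2-methylpent-4-ene-2,3-diol
Product: 19 methyl (2Z,6E,10E)-12-(2,5-dimethoxy-3-methylphenyl)-2-(4-hydroxy-4-methyl-3-oxopentyl)-6,10-dimethyldodeca-2,6,10-trienoate, via dienol 18 (not isolated)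
Conditions: [CpRu(MeCN)3]PF6 (10 mol %), acetone, rt; racemic diol in twofold excess
Reagents that add atoms: none
Why: Ruthenium-catalysed alkene–alkyne coupling, a redox-neutral formal Alder-ene reaction in which all atoms of both partners end up in the product. Once its labile nitrile ligands have made room, the CpRu cation binds the ynoate of 14 and the vinyl group of 17 and couples them oxidatively to a ruthenacyclopentene in which the alkene CH2 (future C4) is bonded to the ester-bearing carbon C3 and ruthenium to C10' and C5. β-Hydride elimination of the carbinol hydrogen on C6 and C–H reductive elimination at C10' give dienol 18, which tautomerises to ketone 19. H and C4 are thereby added to the same face of the alkyne, so C9' and the ester end up cis (2Z). The closest known reactions are the coupling of 2-ynoates with terminal alkenes, which alkylates the α-carbon with cis delivery of hydrogen, and the coupling of alkynes with allylic alcohols, which gives γ,δ-unsaturated ketones. No ring closes and no stereocentre is formed; the carbinol centre of 17 is destroyed, so the racemate serves. The step needs C–C bond formation at the α-carbon, which the polarised ynoate provides, cis addition, which the metallacycle enforces, and reaction of the monosubstituted alkene only, which follows because trisubstituted olefins bind the crowded CpRu centre poorly and the nearer chain olefin, 1,5 to the alkyne, could only react through a strained four-membered ring fused to the metallacycle.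

Step 11
Reactants: 19 methyl (2Z,6E,10E)-12-(2,5-dimethoxy-3-methylphenyl)-2-(4-hydroxy-4-methyl-3-oxopentyl)-6,10-dimethyldodeca-2,6,10-trienoate
Product: 20 methyl (2Z,6E,10E)-12-(2,5-dimethoxy-3-methylphenyl)-6,10-dimethyl-2-[4-methyl-3-oxo-4-(trimethylsilyloxy)pentyl]dodeca-2,6,10-trienoate
Conditions: N-(trimethylsilyl)imidazole (1.5 equiv), CH2Cl2, rt
Reagents that add atoms: N-(trimethylsilyl)imidazole, C[Si](C)(C)n1ccnc1
Why: Silylation of the tertiary alcohol with a neutral silyl donor that does not enolise the ketone; the ether gives the reduction a single, clearly larger ketone substituent and removes the acidic hydroxyl.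

Step 12
Reactants: 20 methyl (2Z,6E,10E)-12-(2,5-dimethoxy-3-methylphenyl)-6,10-dimethyl-2-[4-methyl-3-oxo-4-(trimethylsilyloxy)pentyl]dodeca-2,6,10-trienoate
Product: 21 methyl (2Z,6E,10E)-12-(2,5-dimethoxy-3-methylphenyl)-2-[(3R)-3-hydroxy-4-methyl-4-(trimethylsilyloxy)pentyl]-6,10-dimethyldodeca-2,6,10-trienoate
Conditions: (S)-Me-CBS oxazaborolidine [(S)-1-methyl-3,3-diphenyltetrahydro-1H,3H-pyrrolo[1,2-c][1,3,2]oxazaborole] (0.2 equiv), catecholborane (2 equiv), toluene, −78 to −40 °C
Reagents that add atoms: none
Why: Corey–Bakshi–Shibata reduction; the ketone binds to the catalyst boron anti to the quaternary silyloxy carbon, and with the S catalyst hydride should be delivered to the face that gives the R carbinol, the sense known for tert-alkyl and aryl ketones. Catecholborane is chosen because, unlike BH3, it does not hydroborate the trisubstituted olefins or reduce the enoate at low temperature.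

Step 13
Reactants: 21 methyl (2Z,6E,10E)-12-(2,5-dimethoxy-3-methylphenyl)-2-[(3R)-3-hydroxy-4-methyl-4-(trimethylsilyloxy)pentyl]-6,10-dimethyldodeca-2,6,10-trienoate
Product: 23 (3Z,6R)-3-[(4E,8E)-10-(2,5-dimethoxy-3-methylphenyl)-4,8-dimethyldeca-4,8-dien-1-ylidene]-6-(2-hydroxypropan-2-yl)oxan-2-one, via diol ester 22 (not isolated)
Conditions: CSA (0.1 equiv), MeOH, 0 °C to rt; then solvent switch to toluene, 50 °C
Reagents that add atoms: none
Why: Acid-catalysed methanolysis of the trimethylsilyl ether followed by intramolecular transesterification; the secondary C6 hydroxyl closes the six-membered ring, while the tertiary hydroxyl would have to form a seven-membered ring and stays free. The C6–O bond is not broken, so the R configuration is kept, and the olefin geometry is not touched.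

Step 14
Reactants: 23 (3Z,6R)-3-[(4E,8E)-10-(2,5-dimethoxy-3-methylphenyl)-4,8-dimethyldeca-4,8-dien-1-ylidene]-6-(2-hydroxypropan-2-yl)oxan-2-one
Product: 24 2-[(2E,6E,10Z)-10-[(6R)-6-(2-hydroxypropan-2-yl)-2-oxooxan-3-ylidene]-3,7-dimethyldeca-2,6-dien-1-yl]-6-methylcyclohexa-2,5-diene-1,4-dione (CNP0270314.1)
Conditions: (NH4)2Ce(NO3)6 (2.5 equiv), MeCN/H2O, 0 °C
Reagents that add atoms: water, O
Why: Oxidative demethylation of a hydroquinone dimethyl ether; two one-electron oxidations and attack of water give the para-quinone and two molecules of methanol, and isolated trisubstituted olefins, the lactone and the tertiary alcohol are known to tolerate the reagent at 0 °C.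

## Compound list

1 | 4-methoxy-2-methylphenol | COc1ccc(O)c(C)c1 | starting material
2 | 2-bromo-4-methoxy-6-methylphenol | COc1cc(C)c(O)c(Br)c1 | intermediate
3 | 1-bromo-2,5-dimethoxy-3-methylbenzene | COc1cc(C)c(OC)c(Br)c1 | intermediate
4 | geranyl bromide, (2E)-1-bromo-3,7-dimethylocta-2,6-diene | CC(C)=CCC/C(C)=C/CBr | starting material
5 | (2,5-dimethoxy-3-methylphenyl)magnesium bromide (formed in the flask) | COc1cc(C)c(OC)c([Mg]Br)c1 | intermediate
6 | 1-[(2E)-3,7-dimethylocta-2,6-dien-1-yl]-2,5-dimethoxy-3-methylbenzene | COc1cc(C)c(OC)c(C/C=C(\C)CCC=C(C)C)c1 | intermediate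
7 | (2E,6E)-8-(2,5-dimethoxy-3-methylphenyl)-2,6-dimethylocta-2,6-dien-1-ol | COc1cc(C)c(OC)c(C/C=C(\C)CC/C=C(\C)CO)c1 | intermediate
8 | 1-[(2E,6E)-8-bromo-3,7-dimethylocta-2,6-dien-1-yl]-2,5-dimethoxy-3-methylbenzene | COc1cc(C)c(OC)c(C/C=C(\C)CC/C=C(\C)CBr)c1 | intermediate
9 | 1-(trimethylsilyl)propyne | CC#C[Si](C)(C)C | starting material
10 | [3-(trimethylsilyl)prop-2-yn-1-yl]lithium (formed in the flask) | [Li]CC#C[Si](C)(C)C | intermediate
11 | [(5E,9E)-11-(2,5-dimethoxy-3-methylphenyl)-5,9-dimethylundeca-5,9-dien-1-yn-1-yl]trimethylsilane | COc1cc(C)c(OC)c(C/C=C(\C)CC/C=C(\C)CCC#C[Si](C)(C)C)c1 | intermediate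
12 | 1-[(2E,6E)-3,7-dimethylundeca-2,6-dien-10-yn-1-yl]-2,5-dimethoxy-3-methylbenzene | COc1cc(C)c(OC)c(C/C=C(\C)CC/C=C(\C)CCC#C)c1 | intermediate
13 | [(5E,9E)-11-(2,5-dimethoxy-3-methylphenyl)-5,9-dimethylundeca-5,9-dien-1-yn-1-yl]lithium (formed in the flask) | COc1cc(C)c(OC)c(C/C=C(\C)CC/C=C(\C)CCC#C[Li])c1 | intermediate
14 | methyl (6E,10E)-12-(2,5-dimethoxy-3-methylphenyl)-6,10-dimethyldodeca-6,10-dien-2-ynoate | COc1cc(C)c(OC)c(C/C=C(\C)CC/C=C(\C)CCC#CC(=O)OC)c1 | intermediate
15 | methyl 2-hydroxybut-3-enoate (racemic) | C=CC(O)C(=O)OC | starting material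
16 | 3-hydroxypent-4-en-2-one (racemic, as its bromomagnesium alkoxide, formed in the flask) | C=CC(O)C(C)=O | intermediate
17 | 2-methylpent-4-ene-2,3-diol (racemic) | C=CC(O)C(C)(C)O | intermediate
18 | methyl (2Z,6E,10E)-2-(3,4-dihydroxy-4-methylpent-2-en-1-yl)-12-(2,5-dimethoxy-3-methylphenyl)-6,10-dimethyldodeca-2,6,10-trienoate (dienol, formed in the flask) | COc1cc(C)c(OC)c(C/C=C(\C)CC/C=C(\C)CC/C=C(/CC=C(O)C(C)(C)O)C(=O)OC)c1 | intermediate
19 | methyl (2Z,6E,10E)-12-(2,5-dimethoxy-3-methylphenyl)-2-(4-hydroxy-4-methyl-3-oxopentyl)-6,10-dimethyldodeca-2,6,10-trienoate | COc1cc(C)c(OC)c(C/C=C(\C)CC/C=C(\C)CC/C=C(/CCC(=O)C(C)(C)O)C(=O)OC)c1 | intermediate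
20 | methyl (2Z,6E,10E)-12-(2,5-dimethoxy-3-methylphenyl)-6,10-dimethyl-2-[4-methyl-3-oxo-4-(trimethylsilyloxy)pentyl]dodeca-2,6,10-trienoate | COc1cc(C)c(OC)c(C/C=C(\C)CC/C=C(\C)CC/C=C(/CCC(=O)C(C)(C)O[Si](C)(C)C)C(=O)OC)c1 | intermediate
21 | methyl (2Z,6E,10E)-12-(2,5-dimethoxy-3-methylphenyl)-2-[(3R)-3-hydroxy-4-methyl-4-(trimethylsilyloxy)pentyl]-6,10-dimethyldodeca-2,6,10-trienoate | COc1cc(C)c(OC)c(C/C=C(\C)CC/C=C(\C)CC/C=C(/CC[C@@H](O)C(C)(C)O[Si](C)(C)C)C(=O)OC)c1 | intermediate
22 | methyl (2Z,6E,10E)-2-[(3R)-3,4-dihydroxy-4-methylpentyl]-12-(2,5-dimethoxy-3-methylphenyl)-6,10-dimethyldodeca-2,6,10-trienoate (formed in the flask) | COc1cc(C)c(OC)c(C/C=C(\C)CC/C=C(\C)CC/C=C(/CC[C@@H](O)C(C)(C)O)C(=O)OC)c1 | intermediate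
23 | (3Z,6R)-3-[(4E,8E)-10-(2,5-dimethoxy-3-methylphenyl)-4,8-dimethyldeca-4,8-dien-1-ylidene]-6-(2-hydroxypropan-2-yl)oxan-2-one | COc1cc(C)c(OC)c(C/C=C(\C)CC/C=C(\C)CC/C=C2/CC[C@H](C(C)(C)O)OC2=O)c1 | intermediate
24 | 2-[(2E,6E,10Z)-10-[(6R)-6-(2-hydroxypropan-2-yl)-2-oxooxan-3-ylidene]-3,7-dimethyldeca-2,6-dien-1-yl]-6-methylcyclohexa-2,5-diene-1,4-dione (CNP0270314.1) | CC1=CC(=O)C=C(C/C=C(\C)CC/C=C(\C)CC/C=C2/CC[C@H](C(C)(C)O)OC2=O)C1=O | target

## Step count and risks

Total step count: 14. Longest linear sequence: 13 steps (steps 1 to 8 and 10 to 14); step 9 is a one-step branch.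

**Step 10 (key step).** Most likely to go wrong:
- deactivation of the catalyst through η6-complexation of the CpRu cation by the electron-rich arene of 14;
- consumption of 17 by ruthenium-catalysed redox isomerisation of the allylic alcohol;
- partial erosion of regiocontrol in the oxidative coupling.

The fallback replaces the catalytic coupling by stepwise cis-hydrometalation and cross-coupling, and takes C6 from an enantiopure building block. It sets out from 14 and comes back at 22 and hence 23, so steps 11 and 12 are no longer needed. Pd(PPh3)4-catalysed cis-hydrostannation of 14 with Bu3SnH should give the α-stannyl enoate, methyl (2E,6E,10E)-12-(2,5-dimethoxy-3-methylphenyl)-6,10-dimethyl-2-(tributylstannyl)dodeca-2,6,10-trienoate F1. Iododestannylation with I2 converts it with retention into the α-iodo enoate F2, in which C9' is already cis to the ester. In parallel, methyl (2R)-2-hydroxybut-3-enoate F3, the R enantiomer of 15, is treated as in step 9 to give (3R)-2-methylpent-4-ene-2,3-diol F4, which is silylated (TESOTf, 2,6-lutidine) to the bis(triethylsilyl) ether F5. Hydroboration of F5 with 9-BBN gives the alkylborane F6, and a B-alkyl Suzuki–Miyaura coupling of F6 with F2 (PdCl2(dppf), AsPh3, Cs2CO3, DMF/THF/H2O, rt) forms the C3–C4 bond with retention, giving the bis-silyl ester F7. HF·pyridine then frees both hydroxyls to give 22, which is lactonised to 23 as in the second stage of step 13.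

**Step 4.** Most likely to go wrong: competing allylic oxidation at C4' of the internal olefin, which in 6 is not deactivated by an allylic heteroatom, and over-oxidation of the product to the enal. The fallback moves the oxidation to a substrate whose near olefin is deactivated; it sets out from Grignard reagent 5 (from 3) and comes back at 7. Geranyl acetate F8 is oxidised under the conditions of step 4 to (2E,6E)-8-hydroxy-3,7-dimethylocta-2,6-dien-1-yl acetate F9. An excess of 5 (one equivalent is spent on the hydroxyl), transmetallated to copper with a stoichiometric amount of CuI so that the acetate carbonyl is not attacked, then displaces the allylic acetate of F9 at C1 and should give 7 directly.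

**Step 12.** Most likely to go wrong: slow reduction and insufficient facial discrimination because the ketone is flanked by a quaternary carbon, and hydroboration of the chain if a more reactive borane has to be used. The fallback changes the principle of stereocontrol from steric differentiation to hydroxyl direction; it sets out from 19 and comes back at 22 and hence 23, replacing steps 11 and 12. The unprotected α-hydroxy ketone 19 is hydrogenated with RuCl2[(R)-BINAP] and H2 in methanol; the tertiary hydroxyl chelates ruthenium and the ligand selects the face. By analogy with simple α-hydroxy ketones the R ligand should give the R carbinol 22, which is lactonised as in step 13. Isolated trisubstituted olefins and the trisubstituted enoate are expected to be left alone by this type of catalyst.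

**Step 13.** Most likely to go wrong: incomplete ring closure of the conjugated, α-branched ester under acid mild enough to spare the diene chain, and, if the acid is forced, isomerisation of the Z enoate or ionisation of the tertiary alcohol. The fallback closes the ring by carboxyl activation instead of acid catalysis; it sets out from 22 (obtained from 21 by the methanol stage alone) and comes back at 23. Saponification (LiOH, THF/MeOH/H2O) gives the dihydroxy acid F10, and Yamaguchi lactonisation (2,4,6-trichlorobenzoyl chloride, Et3N, then DMAP, rt) closes ring B; only the secondary hydroxyl can form a six-membered ring.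

## Further compounds

F1 | step 10 | methyl (2E,6E,10E)-12-(2,5-dimethoxy-3-methylphenyl)-6,10-dimethyl-2-(tributylstannyl)dodeca-2,6,10-trienoate | COc1cc(C)c(OC)c(C/C=C(\C)CC/C=C(\C)CC/C=C(/[Sn](CCCC)(CCCC)CCCC)C(=O)OC)c1
F2 | step 10 | methyl (2E,6E,10E)-12-(2,5-dimethoxy-3-methylphenyl)-2-iodo-6,10-dimethyldodeca-2,6,10-trienoate | COc1cc(C)c(OC)c(C/C=C(\C)CC/C=C(\C)CC/C=C(/I)C(=O)OC)c1
F3 | step 10 | methyl (2R)-2-hydroxybut-3-enoate | C=C[C@@H](O)C(=O)OC
F4 | step 10 | (3R)-2-methylpent-4-ene-2,3-diol | C=C[C@@H](O)C(C)(C)O
F5 | step 10 | (3R)-2-methyl-2,3-bis(triethylsilyloxy)pent-4-ene | C=C[C@@H](O[Si](CC)(CC)CC)C(C)(C)O[Si](CC)(CC)CC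
F6 | step 10 | 9-[(3R)-4-methyl-3,4-bis(triethylsilyloxy)pentyl]-9-borabicyclo[3.3.1]nonane | B1(CC[C@@H](O[Si](CC)(CC)CC)C(C)(C)O[Si](CC)(CC)CC)C2CCCC1CCC2
F7 | step 10 | methyl (2Z,6E,10E)-12-(2,5-dimethoxy-3-methylphenyl)-6,10-dimethyl-2-[(3R)-4-methyl-3,4-bis(triethylsilyloxy)pentyl]dodeca-2,6,10-trienoate | COc1cc(C)c(OC)c(C/C=C(\C)CC/C=C(\C)CC/C=C(/CC[C@@H](O[Si](CC)(CC)CC)C(C)(C)O[Si](CC)(CC)CC)C(=O)OC)c1
F8 | step 4 | geranyl acetate, (2E)-3,7-dimethylocta-2,6-dien-1-yl acetate | CC(C)=CCC/C(C)=C/COC(C)=O
F9 | step 4 | (2E,6E)-8-hydroxy-3,7-dimethylocta-2,6-dien-1-yl acetate | CC(=O)OC/C=C(\C)CC/C=C(\C)CO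
F0 | step 12 | none | none
F10 | step 13 | (2Z,6E,10E)-2-[(3R)-3,4-dihydroxy-4-methylpentyl]-12-(2,5-dimethoxy-3-methylphenyl)-6,10-dimethyldodeca-2,6,10-trienoic acid | COc1cc(C)c(OC)c(C/C=C(\C)CC/C=C(\C)CC/C=C(/CC[C@@H](O)C(C)(C)O)C(=O)O)c1
A1 | alternative 1 | pentacarbonyl[(2E)-1-methoxybut-2-en-1-ylidene]chromium | C/C=C/C(OC)=[Cr](=C=O)(=C=O)(=C=O)(=C=O)=C=O
A2 | alternative 1 | (3Z,6R)-3-[(4E,8E)-4,8-dimethyldodeca-4,8-dien-11-yn-1-ylidene]-6-(2-hydroxypropan-2-yl)oxan-2-one | C#CC/C=C(\C)CC/C=C(\C)CC/C=C1/CC[C@H](C(C)(C)O)OC1=O
A3 | alternative 1 | (3Z,6R)-3-[(4E,8E)-10-(2-hydroxy-5-methoxy-3-methylphenyl)-4,8-dimethyldeca-4,8-dien-1-ylidene]-6-(2-hydroxypropan-2-yl)oxan-2-one | COc1cc(C)c(O)c(C/C=C(\C)CC/C=C(\C)CC/C=C2/CC[C@H](C(C)(C)O)OC2=O)c1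
A4 | alternative 2 | (3R,6Z,10E)-3-(tert-butyldimethylsilyloxy)-6-[(tert-butyldimethylsilyloxy)methyl]-2,10-dimethylpentadeca-6,10-dien-14-yn-2-ol | C#CCC/C=C(\C)CC/C=C(\CO[Si](C)(C)C(C)(C)C)CC[C@H](C(C)(C)O)O[Si](C)(C)C(C)(C)C
A5 | alternative 2 | 1-(chloromethyl)-2,5-dimethoxy-3-methylbenzene | COc1cc(C)c(OC)c(CCl)c1
A6 | alternative 2 | (3R,6Z,10E,14E)-3-(tert-butyldimethylsilyloxy)-6-[(tert-butyldimethylsilyloxy)methyl]-16-(2,5-dimethoxy-3-methylphenyl)-2,10,14-trimethylhexadeca-6,10,14-trien-2-ol | COc1cc(C)c(OC)c(C/C=C(\C)CC/C=C(\C)CC/C=C(\CO[Si](C)(C)C(C)(C)C)CC[C@H](C(C)(C)O)O[Si](C)(C)C(C)(C)C)c1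
A7 | alternative 3 | 1,3-dioxoisoindolin-2-yl (4E)-6-(2,5-dimethoxy-3-methylphenyl)-4-methylhex-4-enoate | COc1cc(C)c(OC)c(C/C=C(\C)CCC(=O)ON2C(=O)c3ccccc3C2=O)c1
A8 | alternative 3 | (3Z,6R)-6-(2-hydroxypropan-2-yl)-3-[(4E)-5-iodo-4-methylpent-4-en-1-ylidene]oxan-2-one | I/C=C(\C)CC/C=C1/CC[C@H](C(C)(C)O)OC1=O
A9 | alternative 3 | (3Z,6R)-3-[(4E,8E)-10-(2,5-dimethoxy-3-methylphenyl)-4,8-dimethyldeca-4,8-dien-1-ylidene]-6-(2-hydroxypropan-2-yl)oxan-2-one (identical with 23) | COc1cc(C)c(OC)c(C/C=C(\C)CC/C=C(\C)CC/C=C2/CC[C@H](C(C)(C)O)OC2=O)c1
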